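The constants stand for no real mixture.

The four set-ups below hold the same charges and differ in how much J stands beside J.D, and for how long.

    J + D → J.D, rate k1*[J]*[D]^0.5 (k1 = 43 L⁰·⁵ mol⁻⁰·⁵ h⁻¹)
    J + G → J.G (k2 = 2200 L mol⁻¹ h⁻¹)
    2 J → J2 (k3 = 1.3 L mol⁻¹ h⁻¹)
    J + J.D → J.J.D (k4 = 15 L mol⁻¹ h⁻¹)

| flask | J | D | G | time | remark |
|---|---|---|---|---|---|
| Saturday's | 0.013 M (fed, over 8.00 h) | 6.50 mM | 0.260 mM | 10 h | all but J at the start; J goes in evenly over 8.00 h, the run ends at 10 h |
| Tuesday's | 0.013 M | 6.50 mM | 0.260 mM |  | a single well-mixed tank run continuously and read at steady state, 10 h in it on average |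
| Monday's | 0.013 M | 6.50 mM | 0.260 mM | 10 h | everything together in a closed stirred flask, run for 10 h |
| Friday's | 0.013 M | 6.50 mM (fed, over 8.00 h) | 0.260 mM | 10 h | all but D at the start; D goes in evenly over 8.00 h, the run ends at 10 h |

- percent here means J units held: one J2 or J.J.D counts as two
- where a step has two of a species, its rate is k times that concentration squared, and two are used at each turn
- the stated concentrations are those of everything mixed, before any reaction; amounts are the same in each set-up
- the feed brings no volume worth counting
- run time (Saturday's): 10 h

- the set-up with the highest amount of J.D at the outlet or at the end, in percent of the J put in ("none" if the first two lie within 2 percentage points) (Saturday's / Tuesday's / Monday's / Friday's / none)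
- amount of J.D at the outlet or at the end, in percent of the J put in, Saturday's
- amount of J.D at the outlet or at the end, in percent of the J put in, Tuesday's
- amount of J.D at the outlet or at the end, in percent of the J put in, Monday's
- amount of J.D at the outlet or at the end, in percent of the J put in, Friday's

1. **Exposure.** Let E be the area under the curve of [J] against time. Steps 1 and 4 both carry [J] as a factor, so in a closed vessel with D present from the start, as in Monday's and Saturday's, J.D follows E rather than the clock.

2. **Building.** In step 1 the square root of [D] falls in a straight line with E and reaches zero at E_D = 0.00375 M·h. D is the limiting reagent of step 1, so J.D is capped at 6.50 mM, which is 50.0% of the J charged.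

3. **Loss.** With D at zero, step 4 removes J.D in a pseudo-first-order decay whose rate constant is k4[J]. J.D therefore halves for each half-exposure H = ln(2)/k4 = 0.0462 M·h. E_D is smaller than H, so the reckoning starts the decay from the cap.

4. **Monday's.** After D and G have taken their share, J stands near 6.24 mM. Step 4 uses one J for each J.D lost, so if J.D halves, J falls by 3.25 mM. The mean of that falling J over 10 h gives E = 0.0461 M·h, about one H. The trial is consistent, so Monday's J.D comes to 25.0%.

5. **Saturday's.** The feed has delivered the equivalent of D and G by 4.16 h. The excess then builds to 6.24 mM by the end of the feed and is held there, with no loss of J counted. This gives E = 0.0245 M·h, about half of Monday's. That is 0.530 of H, so Saturday's J.D comes to 34.6%, higher than Monday's. Tuesday's and Friday's are not reckoned here.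

6. **Forecast.** The forecast names Saturday's, with 36.4% for Saturday's, 32.3% for Tuesday's, 27.3% for Monday's and 32.9% for Friday's, on the ground that “low J helps”.

7. **Result.** The best set-up is Saturday's: Saturday's gives 36.5%, Tuesday's 32.3%, Monday's 27.2% and Friday's 33.1%. In Saturday's, J.D reads 42.0% of the charge at 8.00 h, and J reads 39.2% at 8.00 h. Saturday's J then reads 32.9% at 10.0 h. The mean J gives E = 0.00938 M·h, or 0.203 of H, which takes J.D to 36.5%. In Monday's, J reads 30.1% at 5.00 h and 21.4% at 10.0 h, so E = 0.0167 M·h, which takes J.D from 34.8% to 27.1%.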